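**Strategy.** Everything rests on disconnecting the (Z)-C20=C21 trisubstituted alkene. The key step exploits the 1,5-relationship of the C19 and C23 carbinols across that alkene: once O19 and O23 are bridged by a diisopropylsilylene, C20 and C21 can only be joined inside an eight-membered 1,3-dioxa-2-silacyclooctene, where the double bond must be cis. One ring-closing metathesis therefore unites the C15–C20 and C21–C26 halves and fixes the alkene geometry. Its precursor is the mixed silaketal of an isopropenyl carbinol (C15/C17 as a p-methoxybenzylidene acetal) and a homoallylic alcohol (C26 benzoate). C27–C50 is then attached by lithiation–borylation, C1–C14 by a 1,3-anti Mukaiyama aldol, and the 42-membered lactone is closed last.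

Key step: step 11

Remark: atoms are numbered along the macrolide chain (C1 lactone carbonyl, C41 lactone carbinol, C50 terminal methyl) and the target SMILES is read as 2Z,4Z,20Z,38Z with fifteen stereocentres; TBS = tert-butyldimethylsilyl, TES = triethylsilyl, PMB = 4-methoxybenzyl, PMP = 4-methoxyphenyl, Ipc = isopinocampheyl, pin = pinacolato.

**North alcohol (C15–C20)**

Step 1
Reactants: 1 (S)-4-benzyl-3-propionyloxazolidin-2-one
Product: 3 (S)-4-benzyl-3-[(2S,3S)-3-hydroxy-2,4-dimethylpent-4-enoyl]oxazolidin-2-one, via Z-dibutylboron enolate 2 (not isolated)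
Conditions: n-Bu2BOTf, iPr2NEt, CH2Cl2, 0 °C; methacrolein, −78 to 0 °C; pH 7 buffer, MeOH, H2O2
Reagents that add atoms: methacrolein, CC(=C)C=O
Why: Evans syn aldol, in which enolate 2 adds through a chair transition state on the face away from the benzyl group, so that C18 and C19 arise syn with absolute control by the (S)-auxiliary.

Step 2
Reactants: 3 Evans adduct
Product: 4 (2S,3S)-3-hydroxy-N-methoxy-N,2,4-trimethylpent-4-enamide
Conditions: MeONHMe·HCl, AlMe3, THF/CH2Cl2, −20 to 0 °C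
Reagents that add atoms: N,O-dimethylhydroxylamine hydrochloride, CNOC.Cl
Why: Transamidation by Me2AlN(OMe)Me of an imide activated by its free β-hydroxyl removes the auxiliary without epimerising C18 and gives a Weinreb amide that accepts one carbanion only.

Step 3
Reactants: 4 Weinreb amide
Product: 5 ethyl (4S,5S)-5-hydroxy-4,6-dimethyl-3-oxohept-6-enoate
Conditions: EtOAc, LiN(iPr)2 (3.5 equiv), THF, −78 °C; then 4, −78 to −40 °C; aq. NH4Cl
Reagents that add atoms: ethyl acetate, CCOC(C)=O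
Why: Crossed Claisen acylation of the ethyl acetate lithium enolate adds C15 and C16, over-addition being blocked by the chelated tetrahedral adduct and by enolisation of the β-keto ester product.

Step 4
Reactants: 5 β-keto ester
Product: 6 ethyl (3R,4R,5S)-3,5-dihydroxy-4,6-dimethylhept-6-enoate
Conditions: Me4NBH(OAc)3, MeCN/AcOH (1:1), −30 °C
Reagents that add atoms: none
Why: Evans–Saksena reduction, in which the C19 hydroxyl exchanges onto boron and delivers hydride intramolecularly through a chair, should set C17 anti to C19 and so complete the 17,18-anti-18,19-syn triad.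

Step 5
Reactants: 6 anti-diol ester
Product: 7 (3R,4R,5S)-4,6-dimethylhept-6-ene-1,3,5-triol
Conditions: LiAlH4, THF, 0 °C
Reagents that add atoms: none
Why: Hydride reduction of the ester to the C15 primary alcohol leaves the isolated 1,1-disubstituted alkene untouched.

Step 6
Reactants: 7 triol
Product: 8 north alcohol (3S,4S)-4-[(2R,4R)-2-(4-methoxyphenyl)-1,3-dioxan-4-yl]-2-methylpent-1-en-3-ol
Conditions: 4-MeOC6H4CH(OMe)2, CSA (cat.), CH2Cl2, rt
Reagents that add atoms: 4-methoxybenzaldehyde dimethyl acetal, COC(OC)c1ccc(OC)cc1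
Why: Thermodynamic acetalisation should select the all-equatorial O15/O17 dioxane over the acetal of the anti O17/O19 diol, leaving only the C19 hydroxyl free and storing a C17 PMB ether that later directs the C15 aldol.

**South alcohol (C21–C26)**

Step 7
Reactants: 9 butane-1,4-diol
Product: 10 4-hydroxybutyl benzoate
Conditions: PhCOCl (0.3 equiv), Et3N, CH2Cl2, 0 °C
Reagents that add atoms: benzoyl chloride, O=C(Cl)c1ccccc1
Why: Monoacylation of the symmetrical diol used in excess gives a C26 benzoate, chosen because it survives fluoride and is later removed without touching silyl ethers or the acetal.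

Step 8
Reactants: 10 4-hydroxybutyl benzoate
Product: 11 4-oxobutyl benzoate
Conditions: Dess–Martin periodinane, NaHCO3, CH2Cl2, rt
Reagents that add atoms: none
Why: Buffered Dess–Martin oxidation converts the primary alcohol into the aldehyde without affecting the ester.

Step 9
Reactants: 11 4-oxobutyl benzoate
Product: 12 south alcohol (R)-4-hydroxyhept-6-en-1-yl benzoate
Conditions: (−)-Ipc2BOMe, CH2=CHCH2MgBr, Et2O, 0 °C to rt; then 11, −78 °C; NaBO3·4H2O, THF/H2O
Reagents that add atoms: allylmagnesium bromide, C=CC[Mg]Br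
Why: Brown allylboration through a chair transition state, in which the Ipc groups derived from (+)-α-pinene direct allyl transfer to the Si face, should set C23 as R while the ester stays inert at −78 °C.

**Tether, key step and C26 activation**

Step 10
Reactants: 8 north alcohol; 12 south alcohol
Product: 14 mixed diisopropylsilylene bis-ether of O19 of 8 and O23 of 12, via chlorodiisopropylsilyl ether 13 (not isolated)
Conditions: iPr2SiCl2 (3 equiv), imidazole, CH2Cl2, 0 °C to rt; excess silane removed in vacuo; then 12, imidazole, DMF, rt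
Reagents that add atoms: dichlorodiisopropylsilane, CC(C)[Si](Cl)(Cl)C(C)C
Why: Stepwise silyl ether formation, in which the hindered alcohol 8 is first turned into monochlorosilane 13 by excess dichlorosilane and then captures the less hindered alcohol 12, excludes symmetrical bis-ethers.

Step 11
Reactants: 14 mixed silylene bis-ether
Product: 15 eight-membered (Z)-cyclic silylene ether (ring of Si, O19, C19, C20, C21, C22, C23 and O23) with the PMP-acetal chain on C19 and the 3-(benzoyloxy)propyl chain on C23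
Conditions: second-generation Grubbs catalyst RuCl2(PCy3)(H2IMes)(=CHPh) (10 mol%, two portions), toluene, 2 mM, 80 °C, argon sparge
Reagents that add atoms: none
Why: The catalyst initiates at the unhindered monosubstituted C21 alkene of 14, and the resulting Ru=CH–C22 carbene adds intramolecularly across the 1,1-disubstituted C20 alkene to a four-membered metallacycle that collapses with loss of ethylene. The closest known reaction type is temporary silicon-tethered ring-closing metathesis of mixed bis-alkoxysilanes, which is established for Z alkenes but demanding for a trisubstituted alkene in an eight-membered ring. The one ring formed, the 1,3-dioxa-2-silacyclooct-5-ene, closes by metathesis between the alkene carbons C20 and C21. No stereocentre is created, the C19 and C23 carbinols being set beforehand in 8 and 12. The step needs Z geometry at C20=C21 and ring closure in preference to cross-metathesis dimerisation. The first is secured because an eight-membered ring cannot hold an E trisubstituted alkene, the second by the tether together with high dilution, the angle-compressing isopropyl groups on silicon and removal of ethylene.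

Step 12
Reactants: 15 cyclic silylene ether
Product: 16 (Z)-C19,C23-diol (C15/C17 PMP acetal, C26 benzoate)
Conditions: HF·pyridine, pyridine, THF, 0 °C
Reagents that add atoms: none
Why: Buffered fluoride should cleave the dialkoxysilane much faster than it affects the benzoate or the acetal, releasing the (Z)-1,5-diol with the alkene geometry intact.

Step 13
Reactants: 16 (Z)-diol
Product: 17 C19,C23-bis-TBS ether
Conditions: TBSOTf, 2,6-lutidine, CH2Cl2, −78 to 0 °C
Reagents that add atoms: tert-butyldimethylsilyl triflate, CC(C)(C)[Si](C)(C)OS(=O)(=O)C(F)(F)F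
Why: Silyl triflate silylation protects both secondary hydroxyls, including the hindered allylic one, as ethers that last to the final step.

Step 14
Reactants: 17 bis-TBS benzoate
Product: 18 C26 primary alcohol
Conditions: K2CO3, MeOH, rt
Reagents that add atoms: none
Why: Base-catalysed methanolysis removes the benzoate while silyl ethers and the acetal are stable.

Step 15
Reactants: 18 C26 alcohol
Product: 19 C26 iodide
Conditions: I2, PPh3, imidazole, CH2Cl2, 0 °C
Reagents that add atoms: iodine, II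
Why: Appel-type iodination proceeds by SN2 displacement at the primary carbon, and because O23 is silylated no tetrahydrofuran can form.

Step 16
Reactants: 19 C26 iodide
Product: 21 C26 pinacol boronic ester, via C26 alkyllithium 20 (not isolated)
Conditions: t-BuLi (2.1 equiv), Et2O/pentane, −78 °C; then iPrOBpin, −78 °C to rt
Reagents that add atoms: 2-isopropoxy-4,4,5,5-tetramethyl-1,3,2-dioxaborolane, CC(C)OB1OC(C)(C)C(C)(C)O1
Why: Iodine–lithium exchange at −78 °C is faster than any addition of 20 to the remote alkene, and trapping at boron with loss of isopropoxide gives the primary boronic ester needed for the homologation.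

**East fragment (C27–C50)**

Step 17
Reactants: 22 (S)-epichlorohydrin
Product: 24 (S)-2-(but-3-en-1-yl)oxirane, via (S)-1-chlorohex-5-en-2-ol 23 (not isolated)
Conditions: CH2=CHCH2MgCl, CuI (5 mol%), THF, −40 °C; then aq. NaOH, rt
Reagents that add atoms: allylmagnesium chloride, C=CC[Mg]Cl
Why: CuI-catalysed Grignard opening at the unsubstituted epoxide carbon and base closure of chlorohydrin 23 carry the stereocentre of epichlorohydrin unchanged into C31.

Step 18
Reactants: 24 (S)-2-(but-3-en-1-yl)oxirane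
Product: 25 (R)-12-chlorododec-1-en-5-ol
Conditions: Cl(CH2)6MgBr (from Br(CH2)6Cl, Mg, THF), CuI (10 mol%), THF, −30 to 0 °C
Reagents that add atoms: 6-chlorohexylmagnesium bromide, ClCCCCCC[Mg]Br
Why: CuI-catalysed opening at the terminal epoxide carbon installs C32–C38 without touching C31, the Grignard reagent forming at the C–Br bond only.

Step 19
Reactants: 25 chloro alcohol
Product: 26 TBS ether of 25
Conditions: TBSCl, imidazole, DMF, rt
Reagents that add atoms: tert-butyldimethylsilyl chloride, CC(C)(C)[Si](C)(C)Cl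
Why: Standard silylation protects the C31 hydroxyl.

Step 20
Reactants: 26 TBS ether
Product: 28 (R)-5-(tert-butyldimethylsilyloxy)-12-chlorododecan-1-ol, via B-alkyl-9-borabicyclononane 27 (not isolated)
Conditions: 9-BBN, THF, 0 °C to rt; then NaOH, H2O2, 0 °C
Reagents that add atoms: hydrogen peroxide, OO
Why: Anti-Markovnikov hydroboration by the bulky borane and oxidation with retention give the C27 primary alcohol, the alkyl chloride being inert.

Step 21
Reactants: 28 primary alcohol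
Product: 29 C27 N,N-diisopropylcarbamate
Conditions: iPr2NCOCl, Et3N, CH2Cl2, reflux
Reagents that add atoms: N,N-diisopropylcarbamoyl chloride, CC(C)N(C(C)C)C(Cl)=O
Why: Carbamoylation installs the hindered Hoppe carbamate that later directs enantioselective α-lithiation and serves as leaving group.

Step 22
Reactants: 29 chloro carbamate
Product: 31 C38 triphenylphosphonium iodide, via C38 iodide 30 (not isolated)
Conditions: NaI, PPh3, MeCN, reflux
Reagents that add atoms: sodium iodide, [Na+].[I-]; triphenylphosphine, c1ccc(cc1)P(c1ccccc1)c1ccccc1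
Why: Finkelstein exchange followed by SN2 quaternisation at the primary carbon gives the Wittig salt under neutral conditions that carbamate and silyl ether tolerate.

Step 23
Reactants: 32 (R)-propylene oxide
Product: 33 (R)-non-8-en-2-ol
Conditions: CH2=CH(CH2)4MgBr (from 6-bromohex-1-ene, Mg), CuI (10 mol%), THF, −30 to 0 °C
Reagents that add atoms: hex-5-enylmagnesium bromide, C=CCCCC[Mg]Br
Why: CuI-catalysed opening at the CH2 terminus leaves the C49 stereocentre of the epoxide untouched.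

Step 24
Reactants: 33 (R)-non-8-en-2-ol
Product: 34 TBS ether of 33
Conditions: TBSCl, imidazole, DMF, rt
Reagents that add atoms: tert-butyldimethylsilyl chloride, CC(C)(C)[Si](C)(C)Cl
Why: Standard silylation protects the C49 hydroxyl.

Step 25
Reactants: 34 TBS ether
Product: 35 (R)-7-(tert-butyldimethylsilyloxy)octanal
Conditions: OsO4 (2 mol%), NaIO4, 2,6-lutidine, dioxane/H2O, rt
Reagents that add atoms: sodium periodate, [Na+].[O-]I(=O)(=O)=O
Why: Lemieux–Johnson cleavage (OsO4-catalysed dihydroxylation, then periodate scission) converts the terminal alkene into the C43 aldehyde.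

Step 26
Reactants: 1 (S)-4-benzyl-3-propionyloxazolidin-2-one; 35 aldehyde
Product: 37 (S)-4-benzyl-3-[(2S,3R,9R)-9-(tert-butyldimethylsilyloxy)-3-hydroxy-2-methyldecanoyl]oxazolidin-2-one, via chlorotitanium Z-enolate 36 (not isolated)
Conditions: TiCl4 (1.05 equiv), iPr2NEt (1.1 equiv), N-methyl-2-pyrrolidinone (1 equiv), CH2Cl2, 0 °C; then 35, 0 °C; aq. NH4Cl
Reagents that add atoms: none
Why: Titanium-mediated Evans syn aldol, in which soft enolisation by TiCl4 and the amine gives the Z-enolate 36 and this adds to the aliphatic aldehyde through a non-chelated chair transition state on the face away from the benzyl group, sets C42 and C43 syn under auxiliary control.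

Step 27
Reactants: 37 aldol adduct
Product: 38 C43 TBS ether of 37
Conditions: TBSOTf, 2,6-lutidine, CH2Cl2, 0 °C
Reagents that add atoms: tert-butyldimethylsilyl triflate, CC(C)(C)[Si](C)(C)OS(=O)(=O)C(F)(F)F
Why: Silylation at this stage differentiates O43 permanently from the later lactone oxygen O41.

Step 28
Reactants: 38 silylated imide
Product: 39 (2R,3R,9R)-3,9-bis(tert-butyldimethylsilyloxy)-2-methyldecan-1-ol
Conditions: LiBH4, MeOH (1 equiv), THF, 0 °C
Reagents that add atoms: none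
Why: Borohydride reduction of the exocyclic imide carbonyl releases the auxiliary and the C41 primary alcohol without epimerising C42.

Step 29
Reactants: 39 primary alcohol
Product: 40 (2S,3R,9R)-3,9-bis(tert-butyldimethylsilyloxy)-2-methyldecanal
Conditions: Dess–Martin periodinane, NaHCO3, CH2Cl2, rt
Reagents that add atoms: none
Why: Buffered, non-basic oxidation gives the α-methyl aldehyde without epimerisation.

Step 30
Reactants: 40 aldehyde
Product: 41 (4S,5R,6R,12R)-6,12-bis(tert-butyldimethylsilyloxy)-5-methyltridec-1-en-4-ol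
Conditions: (−)-Ipc2BOMe, CH2=CHCH2MgBr, Et2O; then 40, −78 °C; NaOH, H2O2
Reagents that add atoms: allylmagnesium bromide, C=CC[Mg]Br
Why: Brown allylboration on the Si face, where reagent control from the (+)-α-pinene-derived Ipc groups and the Felkin preference of the α-methyl aldehyde reinforce each other, should set C41 syn to C42 and C43.

Step 31
Reactants: 41 homoallylic alcohol
Product: 42 C41 TES ether of 41
Conditions: TESOTf, 2,6-lutidine, CH2Cl2, −78 °C
Reagents that add atoms: triethylsilyl triflate, CC[Si](CC)(CC)OS(=O)(=O)C(F)(F)F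
Why: The more labile triethylsilyl group marks O41 so that it alone can be freed before lactonisation.

Step 32
Reactants: 42 TES ether
Product: 43 C39–C50 aldehyde (3S,4S,5R,11R)-5,11-bis(tert-butyldimethylsilyloxy)-4-methyl-3-(triethylsilyloxy)dodecanal
Conditions: OsO4 (2 mol%), NaIO4, 2,6-lutidine, dioxane/H2O, rt
Reagents that add atoms: sodium periodate, [Na+].[O-]I(=O)(=O)=O
Why: Lemieux–Johnson cleavage of the terminal alkene gives the C39 aldehyde under near-neutral conditions that a β-silyloxy aldehyde tolerates.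

Step 33
Reactants: 31 phosphonium iodide; 43 aldehyde
Product: 45 C27–C50 carbamate with (Z)-C38=C39, via phosphorus ylide 44 (not isolated)
Conditions: NaN(SiMe3)2, THF, −78 to 0 °C; then 43, −78 °C to rt
Reagents that add atoms: none
Why: Salt-free Wittig reaction of the unstabilised ylide 44 passes through the kinetically favoured cis-oxaphosphetane and should give the Z alkene.

**Union of C15–C26 with C27–C50**

Step 34
Reactants: 45 C27–C50 carbamate; 21 C26 boronic ester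
Product: 48 C15–C50 alcohol with free (27R)-hydroxyl, via lithiated carbamate 46 (not isolated), via secondary boronic ester 47 (not isolated)
Conditions: s-BuLi, (−)-sparteine, Et2O, −78 °C, 5 h; then 21, −78 °C; MgBr2·OEt2, reflux; then NaOH, H2O2, THF, 0 °C
Reagents that add atoms: hydrogen peroxide, OO
Why: Hoppe–Aggarwal lithiation–borylation, in which (−)-sparteine-mediated removal of the pro-S proton gives 46, borylation occurs with retention, 1,2-migration of the C26 alkyl group expels the carbamate with inversion and oxidation of 47 proceeds with retention, so that C27 should arise R under reagent control.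

Step 35
Reactants: 48 C27 alcohol
Product: 49 C27 TBS ether
Conditions: TBSOTf, 2,6-lutidine, CH2Cl2, −78 to 0 °C
Reagents that add atoms: tert-butyldimethylsilyl triflate, CC(C)(C)[Si](C)(C)OS(=O)(=O)C(F)(F)F
Why: Silylation protects the new secondary hydroxyl.

Step 36
Reactants: 49 PMP acetal
Product: 50 C15 primary alcohol with C17 PMB ether
Conditions: iBu2AlH, CH2Cl2, −78 to 0 °C
Reagents that add atoms: none
Why: Reductive acetal opening, in which aluminium binds the less hindered O15 and hydride is delivered to the benzylic oxocarbenium ion, leaves the PMB group on the secondary O17 and frees the primary hydroxyl.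

Step 37
Reactants: 50 C15 alcohol
Product: 51 C15 aldehyde
Conditions: Dess–Martin periodinane, NaHCO3, CH2Cl2, rt
Reagents that add atoms: none
Why: Buffered Dess–Martin oxidation gives the β-alkoxy aldehyde without elimination or silyl loss.

**West fragment (C1–C14)**

Step 38
Reactants: 52 ethyl 2-(2-methyl-1,3-dioxolan-2-yl)acetate
Product: 53 2-(2-methyl-1,3-dioxolan-2-yl)acetaldehyde
Conditions: iBu2AlH, CH2Cl2, −78 °C
Reagents that add atoms: none
Why: Partial ester reduction stops at the aldehyde because the tetrahedral aluminium hemiacetal survives at −78 °C until work-up.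

Step 39
Reactants: 53 aldehyde
Product: 54 (S)-1-(2-methyl-1,3-dioxolan-2-yl)pent-4-en-2-ol
Conditions: (−)-Ipc2BOMe, CH2=CHCH2MgBr, Et2O; then 53, −78 °C; NaOH, H2O2
Reagents that add atoms: allylmagnesium bromide, C=CC[Mg]Br
Why: Brown allylboration on the Si face under control of the (+)-α-pinene-derived Ipc groups should set C11 as S.

Step 40
Reactants: 54 homoallylic alcohol
Product: 55 PMB ether of 54
Conditions: NaH, 4-MeOC6H4CH2Cl, Bu4NI (cat.), DMF, 0 °C to rt
Reagents that add atoms: 4-methoxybenzyl chloride, COc1ccc(CCl)cc1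
Why: Williamson etherification under basic conditions spares the ketal and installs the β-alkoxy group that directs the next aldol.

Step 41
Reactants: 55 PMB ether
Product: 56 (S)-3-[(4-methoxybenzyl)oxy]-4-(2-methyl-1,3-dioxolan-2-yl)butanal
Conditions: OsO4 (2 mol%), NaIO4, 2,6-lutidine, dioxane/H2O, rt
Reagents that add atoms: sodium periodate, [Na+].[O-]I(=O)(=O)=O
Why: Lemieux–Johnson cleavage gives the C9 aldehyde and avoids exposing the electron-rich PMB ring to ozone.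

Step 42
Reactants: 56 aldehyde
Product: 57 methyl (5S,7S)-5-hydroxy-7-[(4-methoxybenzyl)oxy]-8-(2-methyl-1,3-dioxolan-2-yl)-3-oxooctanoate
Conditions: CH2=C(OSiMe3)CH=C(OMe)OSiMe3, BF3·OEt2, CH2Cl2, −78 °C
Reagents that add atoms: 1-methoxy-1,3-bis(trimethylsilyloxy)buta-1,3-diene, COC(O[Si](C)(C)C)=CC(=C)O[Si](C)(C)C
Why: Mukaiyama aldol of the Chan diene at its terminal carbon through an open transition state, in which the β-OPMB dipole opposes the activated carbonyl (1,3-anti induction), should set C9 anti to C11 and add C5–C8.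

Step 43
Reactants: 57 δ-hydroxy-β-keto ester
Product: 58 methyl (3R,5R,7S)-3,5-dihydroxy-7-[(4-methoxybenzyl)oxy]-8-(2-methyl-1,3-dioxolan-2-yl)octanoate
Conditions: Me4NBH(OAc)3, MeCN/AcOH (1:1), −30 °C
Reagents that add atoms: none
Why: Evans–Saksena reduction directed by the C9 hydroxyl sets C7 anti to C9 and completes the all-anti C7/C9/C11 array.

Step 44
Reactants: 58 anti diol
Product: 59 C7,C9-bis-TBS ether of 58
Conditions: TBSOTf, 2,6-lutidine, CH2Cl2, −78 to 0 °C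
Reagents that add atoms: tert-butyldimethylsilyl triflate, CC(C)(C)[Si](C)(C)OS(=O)(=O)C(F)(F)F
Why: Silyl triflate with a hindered base silylates both hydroxyls without opening the ketal.

Step 45
Reactants: 59 methyl ester
Product: 60 C5 aldehyde (C5–C14; 7,9-bis-TBS, 11-PMB, C13 ketal)
Conditions: iBu2AlH, CH2Cl2, −78 °C
Reagents that add atoms: none
Why: The β-silyloxy ester gives a stabilised aluminium hemiacetal at −78 °C that releases the aldehyde only on work-up.

Step 46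
Reactants: 60 C5 aldehyde
Product: 61 ethyl (Z)-2-methylenoate (C3–C14) with C3 cis to C6
Conditions: (CF3CH2O)2P(O)CH(CH3)CO2Et, KN(SiMe3)2, 18-crown-6, THF, −78 °C
Reagents that add atoms: ethyl 2-[bis(2,2,2-trifluoroethoxy)phosphoryl]propanoate, CCOC(=O)C(C)P(=O)(OCC(F)(F)F)OCC(F)(F)F
Why: Still–Gennari olefination, in which the electron-poor phosphonate makes elimination from the kinetic adduct fast, should give the (Z)-trisubstituted C4=C5 alkene.

Step 47
Reactants: 61 (Z)-enoate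
Product: 62 (Z)-allylic alcohol (C3 carbinol)
Conditions: iBu2AlH, CH2Cl2, −78 °C
Reagents that add atoms: none
Why: 1,2-Reduction of the unsaturated ester leaves alkene geometry, ketal and ethers untouched.

Step 48
Reactants: 62 allylic alcohol
Product: 63 (Z)-2-methylenal (C3 aldehyde)
Conditions: MnO2, CH2Cl2, rt
Reagents that add atoms: none
Why: Neutral allylic oxidation avoids isomerisation of the Z enal.

Step 49
Reactants: 63 (Z)-enal
Product: 64 methyl (2Z,4Z)-dienoate (C1–C14, C13 ketal)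
Conditions: (CF3CH2O)2P(O)CH2CO2Me, KN(SiMe3)2, 18-crown-6, THF, −78 °C
Reagents that add atoms: methyl 2-[bis(2,2,2-trifluoroethoxy)phosphoryl]acetate, COC(=O)CP(=O)(OCC(F)(F)F)OCC(F)(F)F
Why: A second Still–Gennari olefination should set the (Z)-C2=C3 alkene under kinetic control.

Step 50
Reactants: 64 dienoate ketal
Product: 65 C1–C14 methyl ketone
Conditions: PPTS, acetone/H2O, 50 °C
Reagents that add atoms: water, O
Why: Mild acid-catalysed ketal hydrolysis releases the C13 methyl ketone while secondary TBS ethers, the PMB ether and the dienoate are stable.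

**Union with C1–C14 and endgame**

Step 51
Reactants: 65 methyl ketone; 51 C15 aldehyde
Product: 67 C1–C50 aldol adduct with (15R)-hydroxyl and C13 ketone, via trimethylsilyl enol ether 66 (not isolated)
Conditions: 65, LiN(SiMe3)2, Me3SiCl, Et3N, THF, −78 °C; solvent exchange; then 51, BF3·OEt2, CH2Cl2, −78 °C
Reagents that add atoms: none
Why: Kinetic enolisation at the methyl group gives 66, which adds to the BF3-activated aldehyde through an open transition state in which the C17 OPMB dipole opposes the carbonyl (Mukaiyama aldol, 1,3-anti induction), so that C15 should arise anti to C17.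

Step 52
Reactants: 67 aldol adduct
Product: 68 C13,C15-anti diol
Conditions: Me4NBH(OAc)3, MeCN/AcOH (1:1), −30 °C
Reagents that add atoms: none
Why: Evans–Saksena reduction directed by the C15 hydroxyl sets C13 anti to C15, ketones lacking a β-hydroxyl and the dienoate being inert.

Step 53
Reactants: 68 anti diol
Product: 69 C13,C15-bis-TBS ether
Conditions: TBSOTf, 2,6-lutidine, CH2Cl2, −78 to 0 °C
Reagents that add atoms: tert-butyldimethylsilyl triflate, CC(C)(C)[Si](C)(C)OS(=O)(=O)C(F)(F)F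
Why: Silylation leaves O41 as the only oxygen carrying a labile group.

Step 54
Reactants: 69 fully protected ester
Product: 70 C41 alcohol
Conditions: PPTS, MeOH/CH2Cl2, 0 °C
Reagents that add atoms: none
Why: Acid-catalysed methanolysis removes the triethylsilyl ether much faster than any secondary TBS ether, freeing only the C41 hydroxyl.

Step 55
Reactants: 70 hydroxy ester
Product: 71 seco acid
Conditions: LiOH, THF/MeOH/H2O, rt; 1 M HCl to pH 4
Reagents that add atoms: lithium hydroxide, [Li+].[OH-]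
Why: Saponification of the methyl ester proceeds by acyl–oxygen cleavage and does not disturb the dienoate geometry or the silyl ethers.

Step 56
Reactants: 71 seco acid
Product: 73 protected 42-membered macrolactone, via mixed 2,4,6-trichlorobenzoic anhydride 72 (not isolated)
Conditions: 2,4,6-Cl3C6H2COCl, Et3N, THF, rt; then slow addition to DMAP, toluene, 0.5 mM, 40 °C
Reagents that add atoms: none
Why: Yamaguchi macrolactonisation, in which DMAP transfers the acyl group of 72 to the only free hydroxyl at C41 under high dilution, closes the large and nearly strain-free ring.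

Step 57
Reactants: 73 protected macrolactone
Product: 74 macrolactone with free C11 and C17 hydroxyls
Conditions: DDQ, CH2Cl2/pH 7 buffer, 0 °C
Reagents that add atoms: none
Why: Oxidative cleavage of both PMB ethers by hydride abstraction at the electron-rich benzylic position leaves silyl ethers, alkenes and the electron-poor dienoate untouched.

Step 58
Reactants: 74 deca-TBS macrolactone
Product: 75 CNP0392687.2
Conditions: HF·pyridine, pyridine, THF, 0 °C to rt
Reagents that add atoms: none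
Why: Buffered acidic fluoride removes all ten TBS ethers while minimising acyl migration from O41 and ionisation of the allylic C19 carbinol.

**Compound list**

1 | (S)-4-benzyl-3-propionyloxazolidin-2-one | CCC(=O)N1[C@@H](Cc2ccccc2)COC1=O | starting material
2 | (Z)-dibutylboron enolate of 1 | CCCCB(CCCC)O/C(=C\C)N1[C@@H](Cc2ccccc2)COC1=O | intermediate
3 | (S)-4-benzyl-3-[(2S,3S)-3-hydroxy-2,4-dimethylpent-4-enoyl]oxazolidin-2-one | O=C([C@@H](C)[C@H](O)C(C)=C)N1[C@@H](Cc2ccccc2)COC1=O | intermediate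
4 | (2S,3S)-3-hydroxy-N-methoxy-N,2,4-trimethylpent-4-enamide | CON(C)C(=O)[C@@H](C)[C@H](O)C(C)=C | intermediate
5 | ethyl (4S,5S)-5-hydroxy-4,6-dimethyl-3-oxohept-6-enoate | CCOC(=O)CC(=O)[C@@H](C)[C@H](O)C(C)=C | intermediate
6 | ethyl (3R,4R,5S)-3,5-dihydroxy-4,6-dimethylhept-6-enoate | CCOC(=O)C[C@@H](O)[C@@H](C)[C@H](O)C(C)=C | intermediate
7 | (3R,4R,5S)-4,6-dimethylhept-6-ene-1,3,5-triol | OCC[C@@H](O)[C@@H](C)[C@H](O)C(C)=C | intermediate
8 | north alcohol, (3S,4S)-4-[(2R,4R)-2-(4-methoxyphenyl)-1,3-dioxan-4-yl]-2-methylpent-1-en-3-ol | COc1ccc(cc1)[C@@H]1OCC[C@@H](O1)[C@@H](C)[C@H](O)C(C)=C | intermediate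
9 | butane-1,4-diol | OCCCCO | starting material
10 | 4-hydroxybutyl benzoate | OCCCCOC(=O)c1ccccc1 | intermediate
11 | 4-oxobutyl benzoate | O=CCCCOC(=O)c1ccccc1 | intermediate
12 | south alcohol, (R)-4-hydroxyhept-6-en-1-yl benzoate | C=CC[C@H](O)CCCOC(=O)c1ccccc1 | intermediate
13 | chlorodiisopropylsilyl ether of 8 | COc1ccc(cc1)[C@@H]1OCC[C@@H](O1)[C@@H](C)[C@H](O[Si](Cl)(C(C)C)C(C)C)C(C)=C | intermediate
14 | mixed diisopropylsilylene bis-ether of 8 (O19) and 12 (O23) | COc1ccc(cc1)[C@@H]1OCC[C@@H](O1)[C@@H](C)[C@H](O[Si](C(C)C)(C(C)C)O[C@@H](CC=C)CCCOC(=O)c1ccccc1)C(C)=C | intermediate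
15 | eight-membered (Z)-cyclic silylene ether holding C19–C23, configurations as in 14 | COc1ccc(cc1)[C@@H]1OCC[C@@H](O1)[C@@H](C)[C@@H]1O[Si](C(C)C)(C(C)C)O[C@H](CCCOC(=O)c2ccccc2)C/C=C1/C | intermediate
16 | (Z)-C19,C23-diol, C15/C17 PMP acetal, C26 benzoate | COc1ccc(cc1)[C@@H]1OCC[C@@H](O1)[C@@H](C)[C@H](O)/C(C)=C\C[C@H](O)CCCOC(=O)c1ccccc1 | intermediate
17 | C19,C23-bis-TBS ether of 16 | COc1ccc(cc1)[C@@H]1OCC[C@@H](O1)[C@@H](C)[C@H](O[Si](C)(C)C(C)(C)C)/C(C)=C\C[C@H](O[Si](C)(C)C(C)(C)C)CCCOC(=O)c1ccccc1 | intermediate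
18 | C26 primary alcohol (C15–C26) | COc1ccc(cc1)[C@@H]1OCC[C@@H](O1)[C@@H](C)[C@H](O[Si](C)(C)C(C)(C)C)/C(C)=C\C[C@H](O[Si](C)(C)C(C)(C)C)CCCO | intermediate
19 | C26 iodide (C15–C26) | COc1ccc(cc1)[C@@H]1OCC[C@@H](O1)[C@@H](C)[C@H](O[Si](C)(C)C(C)(C)C)/C(C)=C\C[C@H](O[Si](C)(C)C(C)(C)C)CCCI | intermediate
20 | C26 alkyllithium | COc1ccc(cc1)[C@@H]1OCC[C@@H](O1)[C@@H](C)[C@H](O[Si](C)(C)C(C)(C)C)/C(C)=C\C[C@H](O[Si](C)(C)C(C)(C)C)CCC[Li] | intermediate
21 | C26 pinacol boronic ester (C15–C26) | COc1ccc(cc1)[C@@H]1OCC[C@@H](O1)[C@@H](C)[C@H](O[Si](C)(C)C(C)(C)C)/C(C)=C\C[C@H](O[Si](C)(C)C(C)(C)C)CCCB1OC(C)(C)C(C)(C)O1 | intermediate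
22 | (S)-epichlorohydrin | ClC[C@@H]1CO1 | starting material
23 | (S)-1-chlorohex-5-en-2-ol | ClC[C@@H](O)CCC=C | intermediate
24 | (S)-2-(but-3-en-1-yl)oxirane | C=CCC[C@H]1CO1 | intermediate
25 | (R)-12-chlorododec-1-en-5-ol | C=CCC[C@H](O)CCCCCCCCl | intermediate
26 | TBS ether of 25 | C=CCC[C@H](O[Si](C)(C)C(C)(C)C)CCCCCCCCl | intermediate
27 | B-alkyl-9-borabicyclo[3.3.1]nonane from 26 | B1(CCCC[C@H](O[Si](C)(C)C(C)(C)C)CCCCCCCCl)C2CCCC1CCC2 | intermediate
28 | (R)-5-(tert-butyldimethylsilyloxy)-12-chlorododecan-1-ol | OCCCC[C@H](O[Si](C)(C)C(C)(C)C)CCCCCCCCl | intermediate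
29 | (R)-5-(tert-butyldimethylsilyloxy)-12-chlorododecyl N,N-diisopropylcarbamate | CC(C)N(C(C)C)C(=O)OCCCC[C@H](O[Si](C)(C)C(C)(C)C)CCCCCCCCl | intermediate
30 | corresponding 12-iodide | CC(C)N(C(C)C)C(=O)OCCCC[C@H](O[Si](C)(C)C(C)(C)C)CCCCCCCI | intermediate
31 | C27–C38 triphenylphosphonium iodide | CC(C)N(C(C)C)C(=O)OCCCC[C@H](O[Si](C)(C)C(C)(C)C)CCCCCCC[P+](c1ccccc1)(c1ccccc1)c1ccccc1.[I-] | intermediate
32 | (R)-propylene oxide | C[C@@H]1CO1 | starting material
33 | (R)-non-8-en-2-ol | C=CCCCCC[C@@H](C)O | intermediate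
34 | TBS ether of 33 | C=CCCCCC[C@@H](C)O[Si](C)(C)C(C)(C)C | intermediate
35 | (R)-7-(tert-butyldimethylsilyloxy)octanal | O=CCCCCC[C@@H](C)O[Si](C)(C)C(C)(C)C | intermediate
36 | chlorotitanium (Z)-enolate of 1 | Cl[Ti](Cl)(Cl)O/C(=C\C)N1[C@@H](Cc2ccccc2)COC1=O | intermediate
37 | (S)-4-benzyl-3-[(2S,3R,9R)-9-(tert-butyldimethylsilyloxy)-3-hydroxy-2-methyldecanoyl]oxazolidin-2-one | O=C([C@@H](C)[C@H](O)CCCCC[C@@H](C)O[Si](C)(C)C(C)(C)C)N1[C@@H](Cc2ccccc2)COC1=O | intermediate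
38 | 3-O-TBS ether of 37 | O=C([C@@H](C)[C@H](O[Si](C)(C)C(C)(C)C)CCCCC[C@@H](C)O[Si](C)(C)C(C)(C)C)N1[C@@H](Cc2ccccc2)COC1=O | intermediate
39 | (2R,3R,9R)-3,9-bis(tert-butyldimethylsilyloxy)-2-methyldecan-1-ol | OC[C@@H](C)[C@H](O[Si](C)(C)C(C)(C)C)CCCCC[C@@H](C)O[Si](C)(C)C(C)(C)C | intermediate
40 | (2S,3R,9R)-3,9-bis(tert-butyldimethylsilyloxy)-2-methyldecanal | O=C[C@@H](C)[C@H](O[Si](C)(C)C(C)(C)C)CCCCC[C@@H](C)O[Si](C)(C)C(C)(C)C | intermediate
41 | (4S,5R,6R,12R)-6,12-bis(tert-butyldimethylsilyloxy)-5-methyltridec-1-en-4-ol | C=CC[C@H](O)[C@@H](C)[C@H](O[Si](C)(C)C(C)(C)C)CCCCC[C@@H](C)O[Si](C)(C)C(C)(C)C | intermediate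
42 | 4-O-triethylsilyl ether of 41 | C=CC[C@H](O[Si](CC)(CC)CC)[C@@H](C)[C@H](O[Si](C)(C)C(C)(C)C)CCCCC[C@@H](C)O[Si](C)(C)C(C)(C)C | intermediate
43 | C39–C50 aldehyde, (3S,4S,5R,11R)-5,11-bis(tert-butyldimethylsilyloxy)-4-methyl-3-(triethylsilyloxy)dodecanal | O=CC[C@H](O[Si](CC)(CC)CC)[C@@H](C)[C@H](O[Si](C)(C)C(C)(C)C)CCCCC[C@@H](C)O[Si](C)(C)C(C)(C)C | intermediate
44 | phosphorus ylide from 31 | CC(C)N(C(C)C)C(=O)OCCCC[C@H](O[Si](C)(C)C(C)(C)C)CCCCCCC=P(c1ccccc1)(c1ccccc1)c1ccccc1 | intermediate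
45 | C27–C50 carbamate with (Z)-C38=C39 (31-TBS, 41-TES, 43-TBS, 49-TBS; spatial arrangement as in the target) | CC(C)N(C(C)C)C(=O)OCCCC[C@H](O[Si](C)(C)C(C)(C)C)CCCCCC/C=C\C[C@H](O[Si](CC)(CC)CC)[C@@H](C)[C@H](O[Si](C)(C)C(C)(C)C)CCCCC[C@@H](C)O[Si](C)(C)C(C)(C)C | intermediate
46 | (S)-C27-lithiated carbamate of 45 | [Li][C@H](OC(=O)N(C(C)C)C(C)C)CCC[C@H](O[Si](C)(C)C(C)(C)C)CCCCCC/C=C\C[C@H](O[Si](CC)(CC)CC)[C@@H](C)[C@H](O[Si](C)(C)C(C)(C)C)CCCCC[C@@H](C)O[Si](C)(C)C(C)(C)C | intermediate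
47 | C15–C50 secondary pinacol boronic ester at C27 | COc1ccc(cc1)[C@@H]1OCC[C@@H](O1)[C@@H](C)[C@H](O[Si](C)(C)C(C)(C)C)/C(C)=C\C[C@H](O[Si](C)(C)C(C)(C)C)CCC[C@H](B1OC(C)(C)C(C)(C)O1)CCC[C@H](O[Si](C)(C)C(C)(C)C)CCCCCC/C=C\C[C@H](O[Si](CC)(CC)CC)[C@@H](C)[C@H](O[Si](C)(C)C(C)(C)C)CCCCC[C@@H](C)O[Si](C)(C)C(C)(C)C | intermediate
48 | C15–C50 alcohol with free (27R)-hydroxyl | COc1ccc(cc1)[C@@H]1OCC[C@@H](O1)[C@@H](C)[C@H](O[Si](C)(C)C(C)(C)C)/C(C)=C\C[C@H](O[Si](C)(C)C(C)(C)C)CCC[C@H](O)CCC[C@H](O[Si](C)(C)C(C)(C)C)CCCCCC/C=C\C[C@H](O[Si](CC)(CC)CC)[C@@H](C)[C@H](O[Si](C)(C)C(C)(C)C)CCCCC[C@@H](C)O[Si](C)(C)C(C)(C)C | intermediate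
49 | C27 TBS ether of 48 | COc1ccc(cc1)[C@@H]1OCC[C@@H](O1)[C@@H](C)[C@H](O[Si](C)(C)C(C)(C)C)/C(C)=C\C[C@H](O[Si](C)(C)C(C)(C)C)CCC[C@H](O[Si](C)(C)C(C)(C)C)CCC[C@H](O[Si](C)(C)C(C)(C)C)CCCCCC/C=C\C[C@H](O[Si](CC)(CC)CC)[C@@H](C)[C@H](O[Si](C)(C)C(C)(C)C)CCCCC[C@@H](C)O[Si](C)(C)C(C)(C)C | intermediate
50 | C15 primary alcohol with C17 PMB ether (C15–C50) | OCC[C@@H](OCc1ccc(OC)cc1)[C@@H](C)[C@H](O[Si](C)(C)C(C)(C)C)/C(C)=C\C[C@H](O[Si](C)(C)C(C)(C)C)CCC[C@H](O[Si](C)(C)C(C)(C)C)CCC[C@H](O[Si](C)(C)C(C)(C)C)CCCCCC/C=C\C[C@H](O[Si](CC)(CC)CC)[C@@H](C)[C@H](O[Si](C)(C)C(C)(C)C)CCCCC[C@@H](C)O[Si](C)(C)C(C)(C)C | intermediate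
51 | C15 aldehyde (C15–C50) | O=CC[C@@H](OCc1ccc(OC)cc1)[C@@H](C)[C@H](O[Si](C)(C)C(C)(C)C)/C(C)=C\C[C@H](O[Si](C)(C)C(C)(C)C)CCC[C@H](O[Si](C)(C)C(C)(C)C)CCC[C@H](O[Si](C)(C)C(C)(C)C)CCCCCC/C=C\C[C@H](O[Si](CC)(CC)CC)[C@@H](C)[C@H](O[Si](C)(C)C(C)(C)C)CCCCC[C@@H](C)O[Si](C)(C)C(C)(C)C | intermediate
52 | ethyl 2-(2-methyl-1,3-dioxolan-2-yl)acetate | CCOC(=O)CC1(C)OCCO1 | starting material
53 | 2-(2-methyl-1,3-dioxolan-2-yl)acetaldehyde | O=CCC1(C)OCCO1 | intermediate
54 | (S)-1-(2-methyl-1,3-dioxolan-2-yl)pent-4-en-2-ol | C=CC[C@H](O)CC1(C)OCCO1 | intermediate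
55 | PMB ether of 54 | C=CC[C@H](OCc1ccc(OC)cc1)CC1(C)OCCO1 | intermediate
56 | (S)-3-[(4-methoxybenzyl)oxy]-4-(2-methyl-1,3-dioxolan-2-yl)butanal | O=CC[C@H](OCc1ccc(OC)cc1)CC1(C)OCCO1 | intermediate
57 | methyl (5S,7S)-5-hydroxy-7-[(4-methoxybenzyl)oxy]-8-(2-methyl-1,3-dioxolan-2-yl)-3-oxooctanoate | COC(=O)CC(=O)C[C@@H](O)C[C@H](OCc1ccc(OC)cc1)CC1(C)OCCO1 | intermediate
58 | methyl (3R,5R,7S)-3,5-dihydroxy-7-[(4-methoxybenzyl)oxy]-8-(2-methyl-1,3-dioxolan-2-yl)octanoate | COC(=O)C[C@H](O)C[C@@H](O)C[C@H](OCc1ccc(OC)cc1)CC1(C)OCCO1 | intermediate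
59 | 3,5-bis-TBS ether of 58 | COC(=O)C[C@H](O[Si](C)(C)C(C)(C)C)C[C@@H](O[Si](C)(C)C(C)(C)C)C[C@H](OCc1ccc(OC)cc1)CC1(C)OCCO1 | intermediate
60 | C5 aldehyde (C5–C14), configurations as in 59 | O=CC[C@H](O[Si](C)(C)C(C)(C)C)C[C@@H](O[Si](C)(C)C(C)(C)C)C[C@H](OCc1ccc(OC)cc1)CC1(C)OCCO1 | intermediate
61 | ethyl (Z)-2-methylenoate (C3–C14) | CCOC(=O)/C(C)=C\C[C@H](O[Si](C)(C)C(C)(C)C)C[C@@H](O[Si](C)(C)C(C)(C)C)C[C@H](OCc1ccc(OC)cc1)CC1(C)OCCO1 | intermediate
62 | (Z)-allylic alcohol (C3–C14) | OC/C(C)=C\C[C@H](O[Si](C)(C)C(C)(C)C)C[C@@H](O[Si](C)(C)C(C)(C)C)C[C@H](OCc1ccc(OC)cc1)CC1(C)OCCO1 | intermediate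
63 | (Z)-2-methylenal (C3–C14) | O=C/C(C)=C\C[C@H](O[Si](C)(C)C(C)(C)C)C[C@@H](O[Si](C)(C)C(C)(C)C)C[C@H](OCc1ccc(OC)cc1)CC1(C)OCCO1 | intermediate
64 | methyl (2Z,4Z)-dienoate with C13 ketal (C1–C14) | COC(=O)/C=C\C(C)=C/C[C@H](O[Si](C)(C)C(C)(C)C)C[C@@H](O[Si](C)(C)C(C)(C)C)C[C@H](OCc1ccc(OC)cc1)CC1(C)OCCO1 | intermediate
65 | C1–C14 methyl ketone | COC(=O)/C=C\C(C)=C/C[C@H](O[Si](C)(C)C(C)(C)C)C[C@@H](O[Si](C)(C)C(C)(C)C)C[C@H](OCc1ccc(OC)cc1)CC(C)=O | intermediate
66 | trimethylsilyl enol ether of 65 | COC(=O)/C=C\C(C)=C/C[C@H](O[Si](C)(C)C(C)(C)C)C[C@@H](O[Si](C)(C)C(C)(C)C)C[C@H](OCc1ccc(OC)cc1)CC(=C)O[Si](C)(C)C | intermediate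
67 | C1–C50 aldol adduct (C13 ketone, free C15 hydroxyl) | COC(=O)/C=C\C(C)=C/C[C@H](O[Si](C)(C)C(C)(C)C)C[C@@H](O[Si](C)(C)C(C)(C)C)C[C@H](OCc1ccc(OC)cc1)CC(=O)C[C@H](O)C[C@@H](OCc1ccc(OC)cc1)[C@@H](C)[C@H](O[Si](C)(C)C(C)(C)C)/C(C)=C\C[C@H](O[Si](C)(C)C(C)(C)C)CCC[C@H](O[Si](C)(C)C(C)(C)C)CCC[C@H](O[Si](C)(C)C(C)(C)C)CCCCCC/C=C\C[C@H](O[Si](CC)(CC)CC)[C@@H](C)[C@H](O[Si](C)(C)C(C)(C)C)CCCCC[C@@H](C)O[Si](C)(C)C(C)(C)C | intermediate
68 | C13,C15-anti diol | COC(=O)/C=C\C(C)=C/C[C@H](O[Si](C)(C)C(C)(C)C)C[C@@H](O[Si](C)(C)C(C)(C)C)C[C@H](OCc1ccc(OC)cc1)C[C@@H](O)C[C@H](O)C[C@@H](OCc1ccc(OC)cc1)[C@@H](C)[C@H](O[Si](C)(C)C(C)(C)C)/C(C)=C\C[C@H](O[Si](C)(C)C(C)(C)C)CCC[C@H](O[Si](C)(C)C(C)(C)C)CCC[C@H](O[Si](C)(C)C(C)(C)C)CCCCCC/C=C\C[C@H](O[Si](CC)(CC)CC)[C@@H](C)[C@H](O[Si](C)(C)C(C)(C)C)CCCCC[C@@H](C)O[Si](C)(C)C(C)(C)C | intermediate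
69 | fully protected methyl ester (TBS at O7, O9, O13, O15, O19, O23, O27, O31, O43, O49; PMB at O11, O17; TES at O41) | COC(=O)/C=C\C(C)=C/C[C@H](O[Si](C)(C)C(C)(C)C)C[C@@H](O[Si](C)(C)C(C)(C)C)C[C@H](OCc1ccc(OC)cc1)C[C@@H](O[Si](C)(C)C(C)(C)C)C[C@H](O[Si](C)(C)C(C)(C)C)C[C@@H](OCc1ccc(OC)cc1)[C@@H](C)[C@H](O[Si](C)(C)C(C)(C)C)/C(C)=C\C[C@H](O[Si](C)(C)C(C)(C)C)CCC[C@H](O[Si](C)(C)C(C)(C)C)CCC[C@H](O[Si](C)(C)C(C)(C)C)CCCCCC/C=C\C[C@H](O[Si](CC)(CC)CC)[C@@H](C)[C@H](O[Si](C)(C)C(C)(C)C)CCCCC[C@@H](C)O[Si](C)(C)C(C)(C)C | intermediate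
70 | C41 alcohol (methyl ester) | COC(=O)/C=C\C(C)=C/C[C@H](O[Si](C)(C)C(C)(C)C)C[C@@H](O[Si](C)(C)C(C)(C)C)C[C@H](OCc1ccc(OC)cc1)C[C@@H](O[Si](C)(C)C(C)(C)C)C[C@H](O[Si](C)(C)C(C)(C)C)C[C@@H](OCc1ccc(OC)cc1)[C@@H](C)[C@H](O[Si](C)(C)C(C)(C)C)/C(C)=C\C[C@H](O[Si](C)(C)C(C)(C)C)CCC[C@H](O[Si](C)(C)C(C)(C)C)CCC[C@H](O[Si](C)(C)C(C)(C)C)CCCCCC/C=C\C[C@H](O)[C@@H](C)[C@H](O[Si](C)(C)C(C)(C)C)CCCCC[C@@H](C)O[Si](C)(C)C(C)(C)C | intermediate
71 | seco acid (free C1 acid and C41 hydroxyl) | OC(=O)/C=C\C(C)=C/C[C@H](O[Si](C)(C)C(C)(C)C)C[C@@H](O[Si](C)(C)C(C)(C)C)C[C@H](OCc1ccc(OC)cc1)C[C@@H](O[Si](C)(C)C(C)(C)C)C[C@H](O[Si](C)(C)C(C)(C)C)C[C@@H](OCc1ccc(OC)cc1)[C@@H](C)[C@H](O[Si](C)(C)C(C)(C)C)/C(C)=C\C[C@H](O[Si](C)(C)C(C)(C)C)CCC[C@H](O[Si](C)(C)C(C)(C)C)CCC[C@H](O[Si](C)(C)C(C)(C)C)CCCCCC/C=C\C[C@H](O)[C@@H](C)[C@H](O[Si](C)(C)C(C)(C)C)CCCCC[C@@H](C)O[Si](C)(C)C(C)(C)C | intermediate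
72 | mixed 2,4,6-trichlorobenzoic anhydride of 71 | O=C(c1c(Cl)cc(Cl)cc1Cl)OC(=O)/C=C\C(C)=C/C[C@H](O[Si](C)(C)C(C)(C)C)C[C@@H](O[Si](C)(C)C(C)(C)C)C[C@H](OCc1ccc(OC)cc1)C[C@@H](O[Si](C)(C)C(C)(C)C)C[C@H](O[Si](C)(C)C(C)(C)C)C[C@@H](OCc1ccc(OC)cc1)[C@@H](C)[C@H](O[Si](C)(C)C(C)(C)C)/C(C)=C\C[C@H](O[Si](C)(C)C(C)(C)C)CCC[C@H](O[Si](C)(C)C(C)(C)C)CCC[C@H](O[Si](C)(C)C(C)(C)C)CCCCCC/C=C\C[C@H](O)[C@@H](C)[C@H](O[Si](C)(C)C(C)(C)C)CCCCC[C@@H](C)O[Si](C)(C)C(C)(C)C | intermediate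
73 | protected 42-membered macrolactone (ten TBS ethers, PMB at O11 and O17) | CC1=C/C[C@H](O[Si](C)(C)C(C)(C)C)C[C@@H](O[Si](C)(C)C(C)(C)C)C[C@H](OCc2ccc(OC)cc2)C[C@@H](O[Si](C)(C)C(C)(C)C)C[C@H](O[Si](C)(C)C(C)(C)C)C[C@@H](OCc2ccc(OC)cc2)[C@@H](C)[C@H](O[Si](C)(C)C(C)(C)C)/C(C)=C\C[C@H](O[Si](C)(C)C(C)(C)C)CCC[C@H](O[Si](C)(C)C(C)(C)C)CCC[C@H](O[Si](C)(C)C(C)(C)C)CCCCCC/C=C\C[C@@H]([C@@H](C)[C@H](O[Si](C)(C)C(C)(C)C)CCCCC[C@@H](C)O[Si](C)(C)C(C)(C)C)OC(=O)/C=C\1 | intermediate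
74 | macrolactone with free C11 and C17 hydroxyls (ten TBS ethers) | CC1=C/C[C@H](O[Si](C)(C)C(C)(C)C)C[C@@H](O[Si](C)(C)C(C)(C)C)C[C@H](O)C[C@@H](O[Si](C)(C)C(C)(C)C)C[C@H](O[Si](C)(C)C(C)(C)C)C[C@@H](O)[C@@H](C)[C@H](O[Si](C)(C)C(C)(C)C)/C(C)=C\C[C@H](O[Si](C)(C)C(C)(C)C)CCC[C@H](O[Si](C)(C)C(C)(C)C)CCC[C@H](O[Si](C)(C)C(C)(C)C)CCCCCC/C=C\C[C@@H]([C@@H](C)[C@H](O[Si](C)(C)C(C)(C)C)CCCCC[C@@H](C)O[Si](C)(C)C(C)(C)C)OC(=O)/C=C\1 | intermediate
75 | CNP0392687.2 | CC1=C/C[C@H](O)C[C@@H](O)C[C@H](O)C[C@@H](O)C[C@H](O)C[C@@H](O)[C@@H](C)[C@H](O)/C(C)=C\C[C@H](O)CCC[C@H](O)CCC[C@H](O)CCCCCC/C=C\C[C@@H]([C@@H](C)[C@H](O)CCCCC[C@@H](C)O)OC(=O)/C=C\1 | target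

**Totals and risks**

Total step count: 58. Longest linear sequence: 25 steps (steps 1–6, 10–16, 34–37 and 51–58).

Steps most likely to fail:

1. Step 11. The ruthenium carbene may fail to engage the 1,1-disubstituted C20 alkene, so that cross-metathesis dimerisation at the C21 terminus or catalyst decomposition takes over. The fallback sets out from 8 and 12 and returns to the route at 17. Alcohol 8 would be silylated (TBSOTf, 2,6-lutidine) to its TBS ether F1 and the isopropenyl group cleaved (OsO4 cat., NaIO4) to the α-silyloxy methyl ketone F2. Alcohol 12 would be silylated to the TBS ether F3, cleaved (OsO4 cat., NaIO4) to the aldehyde F4, reduced (NaBH4) to the primary alcohol F5, converted (I2, PPh3, imidazole) into the iodide F6 and heated with PPh3 to give the phosphonium iodide F7. Wittig reaction of the ylide of F7 (NaN(SiMe3)2, THF/HMPA, −78 °C) with ketone F2 should give 17 directly, because unstabilised ylides add to α-alkoxy ketones with high Z selectivity.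

2. Step 34. Incomplete α-lithiation of the large carbamate, or slow 1,2-migration in the boronate, would give low conversion or erode the configuration at C27. The fallback sets out from 45 and 19 and returns at 48. Carbamate 45 would be cleaved with LiAlH4 to the C27 primary alcohol F8 and oxidised (Dess–Martin periodinane) to the C27 aldehyde F9. Iodide 19 would be converted with activated Zn dust into the alkylzinc iodide F10 and with Me3SiCH2Li into the mixed dialkylzinc F11. Addition of F11 to F9 with Ti(OiPr)4 and catalytic (1R,2R)-1,2-bis(trifluoromethanesulfonamido)cyclohexane should transfer the C26 alkyl group to the Si face of the aldehyde and give 48.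

3. Step 56. Activation of the (2Z,4Z)-dienoic acid as an acyl donor may cause Z-to-E isomerisation, and oligomerisation may compete with ring closure. The fallback sets out from 70 and returns at 73. Mitsunobu reaction of 70 with 4-nitrobenzoic acid (PPh3, DIAD) would give the C41-inverted 4-nitrobenzoate F12, and LiOH would hydrolyse both esters to the C41-epimeric seco acid F13. Mitsunobu macrolactonisation of F13 (PPh3, DIAD, toluene, high dilution) would then close the ring by SN2 attack of the carboxylate at the activated C41 oxygen, restoring the 41S configuration of 73 without acyl activation of the dienoic acid.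

Further compounds

F1 | step 11 | TBS ether of 8 | COc1ccc(cc1)[C@@H]1OCC[C@@H](O1)[C@@H](C)[C@H](O[Si](C)(C)C(C)(C)C)C(C)=C
F2 | step 11 | C20 methyl ketone with C19 TBS ether | COc1ccc(cc1)[C@@H]1OCC[C@@H](O1)[C@@H](C)[C@H](O[Si](C)(C)C(C)(C)C)C(C)=O
F3 | step 11 | TBS ether of 12 | C=CC[C@H](O[Si](C)(C)C(C)(C)C)CCCOC(=O)c1ccccc1
F4 | step 11 | C21 aldehyde, 4-(tert-butyldimethylsilyloxy)-6-oxohexyl benzoate | O=CC[C@H](O[Si](C)(C)C(C)(C)C)CCCOC(=O)c1ccccc1
F5 | step 11 | C21 alcohol, 4-(tert-butyldimethylsilyloxy)-6-hydroxyhexyl benzoate | OCC[C@H](O[Si](C)(C)C(C)(C)C)CCCOC(=O)c1ccccc1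
F6 | step 11 | C21 iodide | ICC[C@H](O[Si](C)(C)C(C)(C)C)CCCOC(=O)c1ccccc1
F7 | step 11 | C21 triphenylphosphonium iodide | [I-].c1ccccc1[P+](c1ccccc1)(c1ccccc1)CC[C@H](O[Si](C)(C)C(C)(C)C)CCCOC(=O)c1ccccc1
F8 | step 34 | C27 primary alcohol of the C27–C50 fragment | OCCCC[C@H](O[Si](C)(C)C(C)(C)C)CCCCCC/C=C\C[C@H](O[Si](CC)(CC)CC)[C@@H](C)[C@H](O[Si](C)(C)C(C)(C)C)CCCCC[C@@H](C)O[Si](C)(C)C(C)(C)C
F9 | step 34 | C27 aldehyde of the C27–C50 fragment | O=CCCC[C@H](O[Si](C)(C)C(C)(C)C)CCCCCC/C=C\C[C@H](O[Si](CC)(CC)CC)[C@@H](C)[C@H](O[Si](C)(C)C(C)(C)C)CCCCC[C@@H](C)O[Si](C)(C)C(C)(C)C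
F10 | step 34 | C26 alkylzinc iodide from 19 | COc1ccc(cc1)[C@@H]1OCC[C@@H](O1)[C@@H](C)[C@H](O[Si](C)(C)C(C)(C)C)/C(C)=C\C[C@H](O[Si](C)(C)C(C)(C)C)CCC[Zn]I
F11 | step 34 | C26 alkyl(trimethylsilylmethyl)zinc | COc1ccc(cc1)[C@@H]1OCC[C@@H](O1)[C@@H](C)[C@H](O[Si](C)(C)C(C)(C)C)/C(C)=C\C[C@H](O[Si](C)(C)C(C)(C)C)CCC[Zn]C[Si](C)(C)C
F12 | step 56 | C41-epimeric 4-nitrobenzoate of 70 | COC(=O)/C=C\C(C)=C/C[C@H](O[Si](C)(C)C(C)(C)C)C[C@@H](O[Si](C)(C)C(C)(C)C)C[C@H](OCc1ccc(OC)cc1)C[C@@H](O[Si](C)(C)C(C)(C)C)C[C@H](O[Si](C)(C)C(C)(C)C)C[C@@H](OCc1ccc(OC)cc1)[C@@H](C)[C@H](O[Si](C)(C)C(C)(C)C)/C(C)=C\C[C@H](O[Si](C)(C)C(C)(C)C)CCC[C@H](O[Si](C)(C)C(C)(C)C)CCC[C@H](O[Si](C)(C)C(C)(C)C)CCCCCC/C=C\C[C@@H](OC(=O)c1ccc(cc1)[N+](=O)[O-])[C@@H](C)[C@H](O[Si](C)(C)C(C)(C)C)CCCCC[C@@H](C)O[Si](C)(C)C(C)(C)C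
F13 | step 56 | C41-epimeric seco acid | OC(=O)/C=C\C(C)=C/C[C@H](O[Si](C)(C)C(C)(C)C)C[C@@H](O[Si](C)(C)C(C)(C)C)C[C@H](OCc1ccc(OC)cc1)C[C@@H](O[Si](C)(C)C(C)(C)C)C[C@H](O[Si](C)(C)C(C)(C)C)C[C@@H](OCc1ccc(OC)cc1)[C@@H](C)[C@H](O[Si](C)(C)C(C)(C)C)/C(C)=C\C[C@H](O[Si](C)(C)C(C)(C)C)CCC[C@H](O[Si](C)(C)C(C)(C)C)CCC[C@H](O[Si](C)(C)C(C)(C)C)CCCCCC/C=C\C[C@@H](O)[C@@H](C)[C@H](O[Si](C)(C)C(C)(C)C)CCCCC[C@@H](C)O[Si](C)(C)C(C)(C)C
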